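**Retrosynthetic overview**
- The target diacetate comes from the (Z)-2-alkylbut-2-ene-1,4-diol by acetylation, and the diol from a dimethyl 2-alkylmaleate by ester reduction.
- The maleate arises by syn-carbocupration of dimethyl acetylenedicarboxylate with a homoallylic organocopper; this forms the bond between the butenediol carbon and the chain and fixes the 2Z geometry.
- The homoallylic bromide comes from the (E)-homoallylic alcohol, made from a terminal alkyne by zirconium-catalysed methylalumination and oxirane opening; this fixes the E-trisubstituted alkene.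
- The alkyne comes from (S)-dihydro-α-ionone (methyl ketone to alkyne), itself from (S)-α-ionone by conjugate reduction.
- No ring is formed: the single cyclohexene ring (ring A) and its only stereocentre are bought with (S)-α-ionone and carried through unchanged.

Assumption: (S)-(−)-α-ionone of high enantiomeric purity is taken as a purchasable starting material (enantiopure fragrance reference compound); I have not verified a current catalogue listing, and otherwise it must be obtained by resolving the racemate.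

**Route**

Step 1
Reactants: 1 (S)-α-ionone = (3E)-4-[(1S)-2,6,6-trimethylcyclohex-2-en-1-yl]but-3-en-2-one
Product: 3 (S)-dihydro-α-ionone = 4-[(1S)-2,6,6-trimethylcyclohex-2-en-1-yl]butan-2-one, via triethylsilyl enol ether 2 (not isolated)
Conditions: Et3SiH (1.2 equiv), RhCl(PPh3)3 (1 mol %), toluene, 60 °C; then K2CO3 (cat.), MeOH, rt
Reagents that add atoms: none
Why: RhCl(PPh3)3-catalysed 1,4-hydrosilylation (conjugate reduction) touches only the enone C=C under neutral conditions, so the γ-stereocentre is not epimerised by vinylogous enolisation, and methanolysis of the silyl enol ether after the enone is consumed releases the saturated ketone.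

Step 2
Reactants: 3 (S)-dihydro-α-ionone
Product: 5 (6S)-6-(but-3-yn-1-yl)-1,5,5-trimethylcyclohex-1-ene, via enol diethyl phosphate 4 (not isolated)
Conditions: LiN(i-Pr)2 (1.05 equiv), THF, −78 °C; ClP(O)(OEt)2, −78 °C → rt; then LiN(i-Pr)2 (2.3 equiv), THF, −78 °C → rt; H2O
Reagents that add atoms: none
Why: Kinetic enolisation on the CH3 side, O-phosphorylation and base-induced β-elimination of the enol phosphate (Negishi methyl ketone to terminal alkyne protocol) give the alkyne, while the remote allylic ring C–H is not acidic enough to be touched.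

Step 3
Reactants: 5 (6S)-6-(but-3-yn-1-yl)-1,5,5-trimethylcyclohex-1-ene; 6 trimethylaluminium; 7 oxirane
Product: 10 (3E)-4-methyl-6-[(1S)-2,6,6-trimethylcyclohex-2-en-1-yl]hex-3-en-1-ol, via (E)-alkenyldimethylalane 8 (not isolated), via lithium alkenylalanate 9 (not isolated)
Conditions: Me3Al (2 equiv), Cp2ZrCl2 (0.25 equiv), CH2Cl2, 0 °C → rt; volatiles removed; n-BuLi (1 equiv), THF/hexane, −78 → 0 °C; oxirane (3 equiv), 0 °C → rt; H2O
Reagents that add atoms: trimethylaluminium C[Al](C)C; oxirane C1CO1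
Why: Negishi zirconium-catalysed methylalumination adds Me and Al syn across the terminal alkyne with Al at the terminus, which sets the E-trisubstituted alkene (typically >98 %), and the derived alanate opens oxirane with retention of alkene geometry.

Step 4
Reactants: 10 (3E)-4-methyl-6-[(1S)-2,6,6-trimethylcyclohex-2-en-1-yl]hex-3-en-1-ol; 11 tetrabromomethane
Product: 12 (6S)-6-[(3E)-6-bromo-3-methylhex-3-en-1-yl]-1,5,5-trimethylcyclohex-1-ene
Conditions: CBr4 (1.3 equiv), PPh3 (1.4 equiv), CH2Cl2, 0 °C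
Reagents that add atoms: tetrabromomethane BrC(Br)(Br)Br
Why: The Appel reaction converts the primary alcohol to the bromide by SN2 displacement under essentially neutral conditions that leave both trisubstituted alkenes and the stereocentre alone.

Step 5
Reactants: 12 (6S)-6-[(3E)-6-bromo-3-methylhex-3-en-1-yl]-1,5,5-trimethylcyclohex-1-ene; 13 dimethyl but-2-ynedioate (DMAD)
Product: 17 dimethyl (2Z)-2-[(3E)-4-methyl-6-[(1S)-2,6,6-trimethylcyclohex-2-en-1-yl]hex-3-en-1-yl]but-2-enedioate, via Grignard reagent 14 (not isolated), via alkylcopper reagent 15 (not isolated), via alkenylcopper adduct 16 (not isolated)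
Conditions: Mg, THF, rt → 40 °C; CuBr·SMe2 (1.0 equiv), THF/Me2S, −45 °C; DMAD (0.95 equiv), −78 °C; sat. aq. NH4Cl added at −78 °C
Reagents that add atoms: dimethyl but-2-ynedioate COC(=O)C#CC(=O)OC
Why: Syn-carbocupration of the acetylenedicarboxylate by the organocopper, followed by protonation of the configurationally stable alkenylcopper at −78 °C, puts the alkyl group and H cis and so gives the maleate (Z) geometry.

Step 6
Reactants: 17 dimethyl (2Z)-2-[(3E)-4-methyl-6-[(1S)-2,6,6-trimethylcyclohex-2-en-1-yl]hex-3-en-1-yl]but-2-enedioate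
Product: 18 (2Z)-2-[(3E)-4-methyl-6-[(1S)-2,6,6-trimethylcyclohex-2-en-1-yl]hex-3-en-1-yl]but-2-ene-1,4-diol
Conditions: i-Bu2AlH (5 equiv), CH2Cl2, −78 → 0 °C; aq. potassium sodium tartrate work-up
Reagents that add atoms: none
Why: i-Bu2AlH reduces both conjugated esters by 1,2-hydride delivery (ester reduction) without conjugate reduction, so the Z-alkene is kept and the cis-2-ene-1,4-diol results.

Step 7
Reactants: 18 (2Z)-2-[(3E)-4-methyl-6-[(1S)-2,6,6-trimethylcyclohex-2-en-1-yl]hex-3-en-1-yl]but-2-ene-1,4-diol; 19 acetic anhydride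
Product: 20 (2Z)-2-[(3E)-4-methyl-6-[(1S)-2,6,6-trimethylcyclohex-2-en-1-yl]hex-3-en-1-yl]but-2-ene-1,4-diyl diacetate (target)
Conditions: Ac2O (3 equiv), pyridine, DMAP (cat.), CH2Cl2, 0 °C → rt
Reagents that add atoms: acetic anhydride CC(=O)OC(C)=O
Why: DMAP-catalysed O-acylation (nucleophilic acyl substitution) of the two primary allylic alcohols gives the diacetate without touching the alkenes or the stereocentre.

**Compound list**

1 | (S)-α-ionone, (3E)-4-[(1S)-2,6,6-trimethylcyclohex-2-en-1-yl]but-3-en-2-one | CC(=O)/C=C/[C@@H]1C(C)=CCCC1(C)C | starting material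
2 | triethyl{[4-[(1S)-2,6,6-trimethylcyclohex-2-en-1-yl]but-2-en-2-yl]oxy}silane (E/Z mixture) | CC(O[Si](CC)(CC)CC)=CC[C@@H]1C(C)=CCCC1(C)C | intermediate
3 | (S)-dihydro-α-ionone, 4-[(1S)-2,6,6-trimethylcyclohex-2-en-1-yl]butan-2-one | CC(=O)CC[C@@H]1C(C)=CCCC1(C)C | intermediate
4 | diethyl 4-[(1S)-2,6,6-trimethylcyclohex-2-en-1-yl]but-1-en-2-yl phosphate | C=C(OP(=O)(OCC)OCC)CC[C@@H]1C(C)=CCCC1(C)C | intermediate
5 | (6S)-6-(but-3-yn-1-yl)-1,5,5-trimethylcyclohex-1-ene | C#CCC[C@@H]1C(C)=CCCC1(C)C | intermediate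
6 | trimethylaluminium | C[Al](C)C | starting material
7 | oxirane | C1CO1 | starting material
8 | dimethyl[(1E)-2-methyl-4-[(1S)-2,6,6-trimethylcyclohex-2-en-1-yl]but-1-en-1-yl]alane | C[Al](C)/C=C(\C)CC[C@@H]1C(C)=CCCC1(C)C | intermediate
9 | lithium butyl(dimethyl)[(1E)-2-methyl-4-[(1S)-2,6,6-trimethylcyclohex-2-en-1-yl]but-1-en-1-yl]alanate | [Li+].CCCC[Al-](C)(C)/C=C(\C)CC[C@@H]1C(C)=CCCC1(C)C | intermediate
10 | (3E)-4-methyl-6-[(1S)-2,6,6-trimethylcyclohex-2-en-1-yl]hex-3-en-1-ol | OCC/C=C(\C)CC[C@@H]1C(C)=CCCC1(C)C | intermediate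
11 | tetrabromomethane | BrC(Br)(Br)Br | starting material
12 | (6S)-6-[(3E)-6-bromo-3-methylhex-3-en-1-yl]-1,5,5-trimethylcyclohex-1-ene | BrCC/C=C(\C)CC[C@@H]1C(C)=CCCC1(C)C | intermediate
13 | dimethyl but-2-ynedioate (DMAD) | COC(=O)C#CC(=O)OC | starting material
14 | [(3E)-4-methyl-6-[(1S)-2,6,6-trimethylcyclohex-2-en-1-yl]hex-3-en-1-yl]magnesium bromide | Br[Mg]CC/C=C(\C)CC[C@@H]1C(C)=CCCC1(C)C | intermediate
15 | [(3E)-4-methyl-6-[(1S)-2,6,6-trimethylcyclohex-2-en-1-yl]hex-3-en-1-yl]copper (MgBr2/Me2S complex) | [Cu]CC/C=C(\C)CC[C@@H]1C(C)=CCCC1(C)C | intermediate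
16 | dimethyl (2E)-2-cuprio-3-[(3E)-4-methyl-6-[(1S)-2,6,6-trimethylcyclohex-2-en-1-yl]hex-3-en-1-yl]but-2-enedioate | COC(=O)/C([Cu])=C(/CC/C=C(\C)CC[C@@H]1C(C)=CCCC1(C)C)C(=O)OC | intermediate
17 | dimethyl (2Z)-2-[(3E)-4-methyl-6-[(1S)-2,6,6-trimethylcyclohex-2-en-1-yl]hex-3-en-1-yl]but-2-enedioate | COC(=O)/C=C(/CC/C=C(\C)CC[C@@H]1C(C)=CCCC1(C)C)C(=O)OC | intermediate
18 | (2Z)-2-[(3E)-4-methyl-6-[(1S)-2,6,6-trimethylcyclohex-2-en-1-yl]hex-3-en-1-yl]but-2-ene-1,4-diol | OC/C=C(/CC/C=C(\C)CC[C@@H]1C(C)=CCCC1(C)C)CO | intermediate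
19 | acetic anhydride | CC(=O)OC(C)=O | starting material
20 | (2Z)-2-[(3E)-4-methyl-6-[(1S)-2,6,6-trimethylcyclohex-2-en-1-yl]hex-3-en-1-yl]but-2-ene-1,4-diyl diacetate | CC(=O)OC/C=C(/CC/C=C(\C)CC[C@@H]1C(C)=CCCC1(C)C)COC(C)=O | target

**Totals and risk**

Total step count: 7. Longest linear sequence: 7 steps (1 → 20).

The three steps most likely to fail are steps 2, 3 and 5, with step 5 the riskiest.

Step 2 (methyl ketone to alkyne) can suffer from incomplete regiocontrol in the enolisation or from allene formation. The fallback sets out from ketone 3 and avoids the alkyne altogether by a Julia–Johnson cyclopropylcarbinyl rearrangement. Cyclopropylmagnesium bromide (THF, 0 °C) adds to 3 to give 2-cyclopropyl-4-[(1S)-2,6,6-trimethylcyclohex-2-en-1-yl]butan-2-ol F1 (epimers at the carbinol carbon). Brief treatment with cold 48 % aqueous HBr (or MgBr2·OEt2 in ether) opens the cyclopropane to the homoallylic bromide, and the route is rejoined at 12, so steps 2 to 4 are replaced. The cost is an E/Z ratio of only about 4:1, which must be upgraded on AgNO3-impregnated silica; this is why it is not the main route.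

Step 3 (methylalumination then oxirane opening) may stall at the alanate alkylation. The fallback sets out from alkyne 5, runs the same Me3Al/Cp2ZrCl2 methylalumination but quenches alkenylalane 8 with I2 to isolate (6S)-6-[(3E)-4-iodo-3-methylbut-3-en-1-yl]-1,5,5-trimethylcyclohex-1-ene F2. Lithium–iodine exchange (t-BuLi, 2 equiv, Et2O, −78 °C) gives [(1E)-2-methyl-4-[(1S)-2,6,6-trimethylcyclohex-2-en-1-yl]but-1-en-1-yl]lithium F3, which opens oxirane 7 in the presence of BF3·OEt2 at −78 °C. The route is rejoined at alcohol 10.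

Step 5 (organocopper addition to DMAD) may suffer from Wurtz coupling during Grignard formation, double addition, or Z to E leakage if the alkenylcopper warms before the quench. The fallback sets out from bromide 12 and builds the cis-diol from a butenolide instead of a maleate. Zinc insertion (Zn dust, LiCl, THF, 50 °C) gives [(3E)-4-methyl-6-[(1S)-2,6,6-trimethylcyclohex-2-en-1-yl]hex-3-en-1-yl]zinc bromide F4. Negishi coupling (Pd(PPh3)4, THF, 50 °C) with commercial 4-bromofuran-2(5H)-one gives 4-[(3E)-4-methyl-6-[(1S)-2,6,6-trimethylcyclohex-2-en-1-yl]hex-3-en-1-yl]furan-2(5H)-one F5. Reduction of this butenolide with excess i-Bu2AlH (CH2Cl2, −78 → 0 °C) gives the diol, the lactone ring enforcing the cis relation of the two CH2O groups. The route is rejoined at diol 18, so steps 5 and 6 are replaced.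

**Further compounds**

F1 | step 2 | 2-cyclopropyl-4-[(1S)-2,6,6-trimethylcyclohex-2-en-1-yl]butan-2-ol | CC(O)(CC[C@@H]1C(C)=CCCC1(C)C)C1CC1
F2 | step 3 | (6S)-6-[(3E)-4-iodo-3-methylbut-3-en-1-yl]-1,5,5-trimethylcyclohex-1-ene | I/C=C(\C)CC[C@@H]1C(C)=CCCC1(C)C
F3 | step 3 | [(1E)-2-methyl-4-[(1S)-2,6,6-trimethylcyclohex-2-en-1-yl]but-1-en-1-yl]lithium | [Li]/C=C(\C)CC[C@@H]1C(C)=CCCC1(C)C
F4 | step 5 | [(3E)-4-methyl-6-[(1S)-2,6,6-trimethylcyclohex-2-en-1-yl]hex-3-en-1-yl]zinc bromide | Br[Zn]CC/C=C(\C)CC[C@@H]1C(C)=CCCC1(C)C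
F5 | step 5 | 4-[(3E)-4-methyl-6-[(1S)-2,6,6-trimethylcyclohex-2-en-1-yl]hex-3-en-1-yl]furan-2(5H)-one | O=C1C=C(CC/C=C(\C)CC[C@@H]2C(C)=CCCC2(C)C)CO1
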